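## Structural features

The target is a monocyclic 1,2-dioxane (ring atoms O1–O2–C3–C4–C5–C6; the ester chain is numbered C1–C22 throughout). C3 carries the CH2CO2Me arm (C2, C1), and C6 carries a methoxy group and a sixteen-carbon chain (C7–C22) containing C10≡C11, a conjugated E alkene C12=C13 and a terminal alkene C21=C22. The two stereocentres, C3 (S) and C6 (R), lie 1,4 to each other across the ring and are not adjacent. OMe and the C3 arm are cis, which is the chair with OMe axial (anomeric to O1) and both carbon substituents equatorial. C6 is a peroxyketal carbon whose configuration can be equilibrated through a peroxycarbenium ion, whereas C3 is a secondary peroxide carbon that must be set with absolute control and then left alone. The fragile groups are the O–O bond (hydrogenation catalysts, phosphines, low-valent metals), the β-peroxy ester (bases can open the ring through C2–H or fragment it through C3–H in a Kornblum–DeLaMare reaction), the ketal (acid) and the enyne and terminal alkene (any reagent that saturates C=C). The real difficulty is to form the C3–O2 bond enantioselectively next to an ester-bearing methylene while leaving room to attach an unsaturated chain that cannot coexist with the ring-forming chemistry. The key step uses the fact that C3 and C6 are the two carbons bonded to the peroxide oxygens and that the alkoxy group on C6 is exchangeable. A chiral alkoxy group on C6 of a diene C3=C4–C5=C6 can therefore steer dioxygen onto C3/C6 and later be replaced by OMe.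

## Logic of the disconnections

18 is cut at the C11–C12 bond into 14 and 17. The C12=C13 and C21=C22 alkenes would not survive the reduction of the ring alkene, so they must arrive after it; the cut also splits the molecule into two C11 halves, only one of which carries the peroxide. The forward step must join an sp carbon to an sp2 carbon at room temperature with retention of the E geometry and without reducing O–O, which points to a Sonogashira coupling.

17 is cut at C12=C13 back to 16, and 16 is traced by a change of oxidation level at C13 to 15. One carbon (C12, with its iodine) is added to a commercial C10 chain. The forward olefination must be E-selective and must leave the terminal alkene alone.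

14 is traced to 13 by replacing C11–H with C11–Si. The silyl group keeps C10≡C11 inert to the bases of the early steps and shields it during the ring-alkene reduction. The forward step must break C–Si without a base strong enough to open the β-peroxy ester.

13 is traced to 12 by cutting C6–OMe and putting the alkoxy group of 4 in its place. The stereodirecting group then sits on the one position whose substituent is exchanged anyway, so its removal costs no separate step and 4 is recovered. The forward exchange must run under equilibrium control so that C6 settles as the anomerically favoured 6R centre while C3 stays untouched.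

12 is traced to 11 by introducing the C4=C5 double bond, the retron of a cycloaddition. The forward step must saturate a ring alkene in the presence of O–O, an ester and a silylalkyne, which restricts it to a concerted hydrogen transfer from diimide.

11 is cut at C3–O2 and C6–O1 into 9 and 10. Both ring C–O bonds, the ring and both stereocentres then arise in one step from an open-chain diene. The forward step must be a suprafacial [4+2] addition that beats [2+2] and ene pathways and occurs on one diene face; this requires the (3E,5E) geometry with the alkoxy group outside and a face-differentiating group on that oxygen.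

9 is cut at C3=C4 and at the ester O–CH3 bond into 5 and 6 (through 7 and 8). A three-carbon acid unit is attached to an enal, so the skipped dienoate is made directly in its non-conjugated form. The olefination must be E-selective. As an improvement in the handling of the precursor, the carboxylate is methylated in the same flask, so that neither a free acid (which would hydrolyse the dienol ether) nor excess base (which would move C3=C4 into conjugation) is present.

5 is cut at the C6–O enol-ether bond into 3 and 4. Conjugate addition of an alcohol to an ynal creates enol ether and enal together. The forward step must give the E isomer (alkoxy trans to formyl), which is the thermodynamic one and the one that places the alkoxy group outside in 9.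

3 is cut at C4–C5 to 2, and 2 at C11–Si to 1. A symmetrical commercial C7 diyne supplies C5–C11. The forward steps are a statistical mono-silylation (excess 1 recycled) and a formylation worked up so that the ynal never meets free amine.

## Other disconnections considered

Alternative 1: The cut is at O1–C6 and C6–OMe, leading to the open-chain (3S)-hydroperoxy ketone A1 with the complete C7–C22 chain and C1 as a silyl ether. In the forward key step, acidic methanol lets the C3 hydroperoxide add to the C6 carbonyl (6-exo-trig) and the peroxyhemiketal exchanges OH for OMe, giving A2.
- In its favour: C6 is settled by the same anomeric equilibration as in step 7 of the chosen plan, so the two are equal on that point. The unsaturated chain is complete before any peroxide exists and no ring alkene has to be reduced, so diimide and a palladium coupling on a peroxide are avoided; here the alternative is the better plan. The C3 configuration would come from an SN2 inversion at a carbinol that a reliable asymmetric reduction can supply, which is in principle a firmer source of absolute configuration than facial discrimination by a remote auxiliary; this is also a point for the alternative.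
- Against it: displacement by hydrogen peroxide at a secondary carbon competes with elimination. C1 has to be carried as a protected alcohol, because a leaving group β to an ester would eliminate. Desilylation, a two-stage oxidation through a β-peroxy aldehyde and esterification would then have to be run on the finished polyunsaturated peroxide.
- Comparison: the chosen plan sets C3 and closes the ring in one step and reaches the ester oxidation level from the start. On step count the alternative is expected to be clearly longer, and it puts its weakest step (the peroxide SN2) on an advanced intermediate.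

Alternative 2: The cut is at O2–C3 and C1–C2 (plus the ester C–O bond), leading to the unsaturated hydroperoxyketal A3. In the forward key step, PdCl2 with a chiral bisoxazoline, CO, methanol and a reoxidant would add the C6 hydroperoxide to the terminal alkene (6-exo-trig oxypalladation), and the alkylpalladium would insert CO and be trapped as the methyl ester, giving A4.
- In its favour: three bonds, the ring, C3 and the ester would form in one catalytic step from a precursor only a few steps from simple materials. No stoichiometric auxiliary, no photochemistry and no ring-alkene reduction are needed. On step economy and atom economy it is the better plan on paper.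
- Against it: a hydroperoxide is both nucleophile and oxidant towards palladium. β-Peroxyalkyl complexes of divalent palladium are the intermediates of peroxide-based Wacker-type ketone syntheses and collapse by O–O heterolysis, so ketone formation is expected to outrun CO insertion. CO and zerovalent palladium would also consume the hydroperoxide, and the silylalkyne is a competing ligand. Enantiofacial control of such a closure by a bisoxazoline has no close precedent, so the step would be an unproven method, whereas the chosen cycloaddition belongs to a known reaction class.
- Comparison: A4 is a C6 epimer mixture, but the acid equilibration used in the chosen plan would correct it, so the plans are equal on that point; desilylation and coupling would be the same in both.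

Alternative 3: The cut is at C4=C5, leading to the acyclic bis-allylic peroxide A5. In the forward key step, a second-generation Grubbs catalyst would join the two vinyl groups with loss of ethylene to give the 3,6-dihydro-1,2-dioxine A6.
- In its favour: ring-closing metathesis to six-membered rings is predictable, and dialkyl peroxides are compatible with ruthenium alkylidenes. No facial selectivity is asked of the ring closure itself; in reliability of the ring-forming event it is the better plan. Downstream it is equal to the chosen plan, since A6 needs the same diimide reduction, C6 equilibration, desilylation and coupling.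
- Against it: the difficulty is moved into A5. It needs an enantiopure allylic hydroperoxide β to an ester, which is prone to elimination to a dienoate and is accessible mainly by resolution. It also needs a peroxyketalisation at a fully substituted allylic ketal carbon, where ionisation gives an allyl cation with two sites of attack.
- Comparison: C3 would have to be set before ring closure in a separate operation, whereas the chosen plan sets C3 and closes the ring in the same step. The alkyne would have to stay silylated to avoid enyne metathesis, as in the chosen plan. Overall the route would be longer, with no gain after the ring is closed.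

Key step: step 5

Assumption: the auxiliary is taken to shield one diene face; the route is written for the enantiomer of 4 that leads to 11 with the C3 configuration of the target.

Structure check: the constitution and configuration of 9 and 11 need no correction. The descriptor at C3 is R in 11 (sp2 C4 outranks C2) and S from 12 onwards (C2 outranks C4), with no change in spatial arrangement.

## Route

Step 1
Reactants: 1 hepta-1,6-diyne
Product: 2 hepta-1,6-diyn-1-yl(triisopropyl)silane
Conditions: n-BuLi (1 equiv), THF, −78 °C; i-Pr3SiOTf, −78 °C → rt; 1 used in threefold excess and recovered by distillation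
Reagents that add atoms: triisopropylsilyl trifluoromethanesulfonate, CC(C)[Si](OS(=O)(=O)C(F)(F)F)(C(C)C)C(C)C
Why: Silylation of a lithium acetylide; the excess of the symmetrical diyne keeps double silylation low, and the volatile diyne is recycled.

Step 2
Reactants: 2 hepta-1,6-diyn-1-yl(triisopropyl)silane
Product: 3 8-(triisopropylsilyl)octa-2,7-diynal
Conditions: n-BuLi, THF, −78 °C; DMF, −78 → 0 °C; inverse quench into aq. KH2PO4
Reagents that add atoms: N,N-dimethylformamide, CN(C)C=O
Why: Formylation of a lithium acetylide with DMF; the buffered inverse quench protonates the liberated dimethylamine so that it cannot add to the ynal.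

Step 3
Reactants: 3 8-(triisopropylsilyl)octa-2,7-diynal; 4 trans-2-phenylcyclohexan-1-ol (enantiomer selected for 3R in 11)
Product: 5 (2E)-3-[(trans-2-phenylcyclohexyl)oxy]-8-(triisopropylsilyl)oct-2-en-7-ynal
Conditions: PMe3 (20 mol%), CH2Cl2, 0 °C → rt
Reagents that add atoms: none
Why: Phosphine-catalysed oxa-Michael addition to an activated alkyne: PMe3 adds at C6, the zwitterion deprotonates the alcohol, the alkoxide adds at C6 and the phosphine is expelled. Reversible addition–elimination equilibrates the product to the E isomer with alkoxy trans to formyl; no stereocentre is formed and those of the auxiliary are untouched.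

Step 4
Reactants: 5 (2E)-3-[(trans-2-phenylcyclohexyl)oxy]-8-(triisopropylsilyl)oct-2-en-7-ynal; 6 (2-carboxyethyl)triphenylphosphonium bromide
Product: 9 methyl (3E,5E)-6-[(trans-2-phenylcyclohexyl)oxy]-11-(triisopropylsilyl)undeca-3,5-dien-10-ynoate, via sodium 3-(triphenylphosphoranylidene)propanoate 7 (not isolated), via sodium dienoate 8 (not isolated)
Conditions: 6, NaN(SiMe3)2 (2 equiv per 6), THF, −78 → 0 °C; 5, −78 °C → rt; then MeI, DMF, rt
Reagents that add atoms: iodomethane, CI
Why: Wittig olefination with a carboxylate-bearing ylide, which with conjugated aldehydes should give mainly the E alkene at C3=C4, while the basic medium leaves the C5=C6 geometry alone. O-Methylation of the carboxylate in the same flask means that the acid-labile dienol ether never meets a free carboxylic acid, and the absence of excess strong base keeps the skipped dienoate from moving into conjugation.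

Step 5
Reactants: 9 methyl (3E,5E)-6-[(trans-2-phenylcyclohexyl)oxy]-11-(triisopropylsilyl)undeca-3,5-dien-10-ynoate; 10 dioxygen (excited to its singlet state)
Product: 11 methyl 2-[(3R,6R)-6-[(trans-2-phenylcyclohexyl)oxy]-6-[5-(triisopropylsilyl)pent-4-yn-1-yl]-3,6-dihydro-1,2-dioxin-3-yl]acetate
Conditions: O2, tetraphenylporphyrin (1 mol%), visible light, CH2Cl2 (stored over K2CO3), −78 °C
Reagents that add atoms: none
Why: Sensitised dioxygen adds as the 2π partner across C3 and C6 of the s-cis dienol ether in one suprafacial, asynchronous event in which bonding leads at C3 and the developing positive charge at C6 is stabilised by the ether oxygen. The closest known reaction type is the photooxygenation of 1-alkoxy-1,3-dienes, including dienol ethers of chiral alcohols, to 3-alkoxy-3,6-dihydro-1,2-dioxines. The six-membered ring is closed by cycloaddition, with both C–O bonds made in the same step, and not by an exo or endo cyclisation of a chain. The relative configuration follows from suprafaciality and the (3E,5E) geometry: the two outside groups, the alkoxy on C6 and CH2CO2Me on C3, end up cis, which fixes C6 relative to C3. The absolute configuration at C3 is controlled by the auxiliary, whose trans-phenyl group should lie over one face of the C5=C6–O unit so that dioxygen enters from the open face. The step needs chemoselectivity for [4+2] over dioxetane and ene pathways, which the outside position of the donor oxygen, the E geometry at C3=C4, the low temperature and the weakly polar solvent favour. The silylalkyne, ester and arene are inert to singlet oxygen, and the product of attack on the other face is a diastereomer that can be removed by chromatography here or at 12.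

Step 6
Reactants: 11 methyl 2-[(3R,6R)-6-[(trans-2-phenylcyclohexyl)oxy]-6-[5-(triisopropylsilyl)pent-4-yn-1-yl]-3,6-dihydro-1,2-dioxin-3-yl]acetate
Product: 12 methyl 2-[(3S,6R)-6-[(trans-2-phenylcyclohexyl)oxy]-6-[5-(triisopropylsilyl)pent-4-yn-1-yl]-1,2-dioxan-3-yl]acetate
Conditions: KO2CN=NCO2K, AcOH, CH2Cl2, −20 → 0 °C
Reagents that add atoms: none
Why: Diimide reduction: HN=NH from the decarboxylating azodicarboxylate transfers two hydrogens in a concerted six-centre step to the cis ring alkene and does not cleave O–O. The bulky silyl group shields C10≡C11, and no stereocentre is touched (only the C3 descriptor changes).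

Step 7
Reactants: 12 methyl 2-[(3S,6R)-6-[(trans-2-phenylcyclohexyl)oxy]-6-[5-(triisopropylsilyl)pent-4-yn-1-yl]-1,2-dioxan-3-yl]acetate
Product: 13 methyl 2-[(3S,6R)-6-methoxy-6-[5-(triisopropylsilyl)pent-4-yn-1-yl]-1,2-dioxan-3-yl]acetate
Conditions: TsOH·H2O (10 mol%), MeOH, 0 °C → rt
Reagents that add atoms: methanol, CO
Why: Acid-catalysed transketalisation through the C6 peroxycarbenium ion with methanol as solvent; under equilibrium control OMe goes axial (anomeric effect) and both carbon substituents equatorial, which is the 6R centre with OMe cis to the C3 arm. C3 cannot ionise and keeps its configuration, the methyl ester is degenerate in methanol, and 4 is recovered.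

Step 8
Reactants: 13 methyl 2-[(3S,6R)-6-methoxy-6-[5-(triisopropylsilyl)pent-4-yn-1-yl]-1,2-dioxan-3-yl]acetate
Product: 14 methyl 2-[(3S,6R)-6-methoxy-6-(pent-4-yn-1-yl)-1,2-dioxan-3-yl]acetate
Conditions: Bu4NF, AcOH (1:1), THF, 0 °C → rt
Reagents that add atoms: none
Why: Fluoride-induced protodesilylation of an alkynylsilane; buffering with acetic acid keeps the medium from becoming basic enough to open the β-peroxy ester by elimination.

Step 9
Reactants: 15 dec-9-en-1-ol
Product: 16 dec-9-enal
Conditions: TEMPO (10 mol%), PhI(OAc)2, CH2Cl2, rt
Reagents that add atoms: none
Why: Oxoammonium-mediated oxidation of a primary alcohol, which stops at the aldehyde and leaves the terminal alkene alone.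

Step 10
Reactants: 16 dec-9-enal
Product: 17 (1E)-1-iodoundeca-1,10-diene
Conditions: CrCl2, CHI3, THF, 0 °C → rt
Reagents that add atoms: iodoform, IC(I)I
Why: Takai olefination: the geminal dichromium species from iodoform adds to the aldehyde and elimination gives the E iodoalkene; the isolated terminal alkene is inert.

Step 11
Reactants: 14 methyl 2-[(3S,6R)-6-methoxy-6-(pent-4-yn-1-yl)-1,2-dioxan-3-yl]acetate; 17 (1E)-1-iodoundeca-1,10-diene
Product: 18 methyl 2-[(3S,6R)-6-[(6E)-hexadeca-6,15-dien-4-yn-1-yl]-6-methoxy-1,2-dioxan-3-yl]acetate
Conditions: Pd(PPh3)4 (5 mol%), CuI (10 mol%), Et3N, THF, rt, degassed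
Reagents that add atoms: none
Why: Sonogashira coupling: zerovalent palladium inserts into the C–I bond with retention, the copper acetylide transmetalates and reductive elimination forms C11–C12. At room temperature with a mild amine the dialkyl peroxyketal and the β-peroxy ester should survive, and the E geometry is retained.

## Compound list

1 | hepta-1,6-diyne | C#CCCCC#C | starting material
2 | hepta-1,6-diyn-1-yl(triisopropyl)silane | CC(C)[Si](C(C)C)(C(C)C)C#CCCCC#C | intermediate
3 | 8-(triisopropylsilyl)octa-2,7-diynal | CC(C)[Si](C(C)C)(C(C)C)C#CCCCC#CC=O | intermediate
4 | trans-2-phenylcyclohexan-1-ol (one enantiomer; drawn without its configuration throughout, whether free or bound) | OC1CCCCC1c1ccccc1 | starting material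
5 | (2E)-3-[(trans-2-phenylcyclohexyl)oxy]-8-(triisopropylsilyl)oct-2-en-7-ynal | CC(C)[Si](C(C)C)(C(C)C)C#CCCC/C(OC1CCCCC1c1ccccc1)=C\C=O | intermediate
6 | (2-carboxyethyl)triphenylphosphonium bromide | OC(=O)CC[P+](c1ccccc1)(c1ccccc1)c1ccccc1.[Br-] | starting material
7 | sodium 3-(triphenylphosphoranylidene)propanoate | [Na+].[O-]C(=O)CC=P(c1ccccc1)(c1ccccc1)c1ccccc1 | intermediate (not isolated)
8 | sodium (3E,5E)-6-[(trans-2-phenylcyclohexyl)oxy]-11-(triisopropylsilyl)undeca-3,5-dien-10-ynoate | CC(C)[Si](C(C)C)(C(C)C)C#CCCC/C(OC1CCCCC1c1ccccc1)=C\C=C\CC(=O)[O-].[Na+] | intermediate (not isolated)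
9 | methyl (3E,5E)-6-[(trans-2-phenylcyclohexyl)oxy]-11-(triisopropylsilyl)undeca-3,5-dien-10-ynoate | CC(C)[Si](C(C)C)(C(C)C)C#CCCC/C(OC1CCCCC1c1ccccc1)=C\C=C\CC(=O)OC | intermediate
10 | dioxygen (used as singlet oxygen) | O=O | starting material
11 | methyl 2-[(3R,6R)-6-[(trans-2-phenylcyclohexyl)oxy]-6-[5-(triisopropylsilyl)pent-4-yn-1-yl]-3,6-dihydro-1,2-dioxin-3-yl]acetate | CC(C)[Si](C(C)C)(C(C)C)C#CCCC[C@]1(OC2CCCCC2c2ccccc2)C=C[C@@H](CC(=O)OC)OO1 | intermediate
12 | methyl 2-[(3S,6R)-6-[(trans-2-phenylcyclohexyl)oxy]-6-[5-(triisopropylsilyl)pent-4-yn-1-yl]-1,2-dioxan-3-yl]acetate | CC(C)[Si](C(C)C)(C(C)C)C#CCCC[C@]1(OC2CCCCC2c2ccccc2)CC[C@@H](CC(=O)OC)OO1 | intermediate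
13 | methyl 2-[(3S,6R)-6-methoxy-6-[5-(triisopropylsilyl)pent-4-yn-1-yl]-1,2-dioxan-3-yl]acetate | CC(C)[Si](C(C)C)(C(C)C)C#CCCC[C@]1(OC)CC[C@@H](CC(=O)OC)OO1 | intermediate
14 | methyl 2-[(3S,6R)-6-methoxy-6-(pent-4-yn-1-yl)-1,2-dioxan-3-yl]acetate | C#CCCC[C@]1(OC)CC[C@@H](CC(=O)OC)OO1 | intermediate
15 | dec-9-en-1-ol | C=CCCCCCCCCO | starting material
16 | dec-9-enal | C=CCCCCCCCC=O | intermediate
17 | (1E)-1-iodoundeca-1,10-diene | C=CCCCCCCC/C=C/I | intermediate
18 | methyl 2-[(3S,6R)-6-[(6E)-hexadeca-6,15-dien-4-yn-1-yl]-6-methoxy-1,2-dioxan-3-yl]acetate | C=CCCCCCCC/C=C/C#CCCC[C@]1(OC)CC[C@@H](CC(=O)OC)OO1 | target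

## Step count and least certain steps

Total step count: 11. Longest linear sequence: 9 steps (steps 1 to 8, then step 11); steps 9 and 10 form the two-step side branch.

Step 5 (key step). The most likely failure is poor π-facial discrimination. The stereocentres of the auxiliary are three bonds from C6 and the two C–O bonds can rotate, so both diene faces may react at similar rates. In addition, the inside C7 methylene forces the s-cis conformer to twist, which lets dioxetane and ene pathways compete. Facial leakage costs material and not optical purity, because the two cycloadducts are diastereomers and can be separated at 11 or 12.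

If the induction is too low to be useful, the fallback takes the absolute configuration from a resolution instead. It sets out from 3 and returns at 13. Methanol is added to 3 with PMe3 as catalyst to give (2E)-3-methoxy-8-(triisopropylsilyl)oct-2-en-7-ynal F1. The olefination and methylation of step 4 should convert it into methyl (3E,5E)-6-methoxy-11-(triisopropylsilyl)undeca-3,5-dien-10-ynoate F2. Photooxygenation as in step 5 should give the racemic cis-configured methyl 2-[(3R*,6R*)-6-methoxy-6-[5-(triisopropylsilyl)pent-4-yn-1-yl]-3,6-dihydro-1,2-dioxin-3-yl]acetate F3. Diimide as in step 6 should give racemic methyl 2-[(3S*,6R*)-6-methoxy-6-[5-(triisopropylsilyl)pent-4-yn-1-yl]-1,2-dioxan-3-yl]acetate F4, which is resolved by preparative chromatography on a polysaccharide chiral stationary phase to give 13. In this variant the methoxy group is in place from the start, so step 7 is not needed.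

Step 4. The most likely failure is erosion of the E geometry at C3=C4 (the ylide is not a stabilised one, and its E preference rests on the carboxylate effect), or base-induced migration of C3=C4 into conjugation with the ester once the ester has formed.

The fallback sets out from 5 and returns at 9 without any carboxylate or strong base. Takai iodo-olefination of 5 (CrCl2, CHI3, THF) should give {(6E,8E)-9-iodo-6-[(trans-2-phenylcyclohexyl)oxy]nona-6,8-dien-1-yn-1-yl}triisopropylsilane F5. Coupling of F5 with the Reformatsky reagent BrZnCH2CO2Me under Pd(PPh3)4 in THF/DMPU (a Negishi-type sp2–sp3 coupling with retention of alkene geometry) should give 9.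

Step 3. The most likely failure is consumption of the ynal by phosphine-induced oligomerisation before the hindered secondary alcohol has added, or incomplete equilibration to the E isomer.

The fallback sets out from 2 and returns at 5 and uses the ester series, in which this addition is best established. Treatment of 2 with n-BuLi and ClCO2Me gives methyl 8-(triisopropylsilyl)octa-2,7-diynoate F6. PMe3-catalysed addition of 4 should give methyl (2E)-3-[(trans-2-phenylcyclohexyl)oxy]-8-(triisopropylsilyl)oct-2-en-7-ynoate F7. Reduction with i-Bu2AlH at −78 °C gives (2E)-3-[(trans-2-phenylcyclohexyl)oxy]-8-(triisopropylsilyl)oct-2-en-7-yn-1-ol F8, and MnO2 in CH2Cl2 oxidises the allylic alcohol to 5.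

Step 6. The most likely failure is slow hydrogen transfer to a ring alkene that is shielded by the bulky alkoxy group on C6. The long exposure to excess reagent would allow reduction of C10≡C11 to begin and let acetic acid ionise the allylic peroxyketal.

The fallback reverses the order of exchange and reduction; it sets out from 11 and returns at 13. Brief treatment of 11 with TsOH in methanol at low temperature should give methyl 2-[(3R,6R)-6-methoxy-6-[5-(triisopropylsilyl)pent-4-yn-1-yl]-3,6-dihydro-1,2-dioxin-3-yl]acetate F9, with 4 recovered. Diimide reduction of the less hindered F9 then gives 13 directly.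

## Further compounds

F1 | step 5 | (2E)-3-methoxy-8-(triisopropylsilyl)oct-2-en-7-ynal | CC(C)[Si](C(C)C)(C(C)C)C#CCCC/C(OC)=C\C=O
F2 | step 5 | methyl (3E,5E)-6-methoxy-11-(triisopropylsilyl)undeca-3,5-dien-10-ynoate | CC(C)[Si](C(C)C)(C(C)C)C#CCCC/C(OC)=C\C=C\CC(=O)OC
F3 | step 5 | racemic methyl 2-[(3R*,6R*)-6-methoxy-6-[5-(triisopropylsilyl)pent-4-yn-1-yl]-3,6-dihydro-1,2-dioxin-3-yl]acetate (both enantiomers) | CC(C)[Si](C(C)C)(C(C)C)C#CCCC[C@]1(OC)C=C[C@@H](CC(=O)OC)OO1.CC(C)[Si](C(C)C)(C(C)C)C#CCCC[C@@]1(OC)C=C[C@H](CC(=O)OC)OO1
F4 | step 5 | racemic methyl 2-[(3S*,6R*)-6-methoxy-6-[5-(triisopropylsilyl)pent-4-yn-1-yl]-1,2-dioxan-3-yl]acetate (both enantiomers) | CC(C)[Si](C(C)C)(C(C)C)C#CCCC[C@]1(OC)CC[C@@H](CC(=O)OC)OO1.CC(C)[Si](C(C)C)(C(C)C)C#CCCC[C@@]1(OC)CC[C@H](CC(=O)OC)OO1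
F5 | step 4 | {(6E,8E)-9-iodo-6-[(trans-2-phenylcyclohexyl)oxy]nona-6,8-dien-1-yn-1-yl}triisopropylsilane | CC(C)[Si](C(C)C)(C(C)C)C#CCCC/C(OC1CCCCC1c1ccccc1)=C\C=C\I
F6 | step 3 | methyl 8-(triisopropylsilyl)octa-2,7-diynoate | CC(C)[Si](C(C)C)(C(C)C)C#CCCCC#CC(=O)OC
F7 | step 3 | methyl (2E)-3-[(trans-2-phenylcyclohexyl)oxy]-8-(triisopropylsilyl)oct-2-en-7-ynoate | CC(C)[Si](C(C)C)(C(C)C)C#CCCC/C(OC1CCCCC1c1ccccc1)=C\C(=O)OC
F8 | step 3 | (2E)-3-[(trans-2-phenylcyclohexyl)oxy]-8-(triisopropylsilyl)oct-2-en-7-yn-1-ol | CC(C)[Si](C(C)C)(C(C)C)C#CCCC/C(OC1CCCCC1c1ccccc1)=C\CO
F9 | step 6 | methyl 2-[(3R,6R)-6-methoxy-6-[5-(triisopropylsilyl)pent-4-yn-1-yl]-3,6-dihydro-1,2-dioxin-3-yl]acetate | CC(C)[Si](C(C)C)(C(C)C)C#CCCC[C@]1(OC)C=C[C@@H](CC(=O)OC)OO1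
A1 | alternative 1 | (3S,12E)-1-{[tert-butyl(diphenyl)silyl]oxy}-3-hydroperoxydocosa-12,21-dien-10-yn-6-one | C=CCCCCCCC/C=C/C#CCCCC(=O)CC[C@@H](CCO[Si](c1ccccc1)(c1ccccc1)C(C)(C)C)OO
A2 | alternative 1 | tert-butyl{2-[(3S,6R)-6-[(6E)-hexadeca-6,15-dien-4-yn-1-yl]-6-methoxy-1,2-dioxan-3-yl]ethoxy}diphenylsilane | C=CCCCCCCC/C=C/C#CCCC[C@]1(OC)CC[C@@H](CCO[Si](c2ccccc2)(c2ccccc2)C(C)(C)C)OO1
A3 | alternative 2 | (6-hydroperoxy-6-methoxydec-9-en-1-yn-1-yl)triisopropylsilane (racemic) | CC(C)[Si](C(C)C)(C(C)C)C#CCCCC(OC)(OO)CCC=C
A4 | alternative 2 | methyl 2-[(3S)-6-methoxy-6-[5-(triisopropylsilyl)pent-4-yn-1-yl]-1,2-dioxan-3-yl]acetate (C6 epimers) | CC(C)[Si](C(C)C)(C(C)C)C#CCCCC1(OC)CC[C@@H](CC(=O)OC)OO1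
A5 | alternative 3 | methyl (3R)-3-{[3-methoxy-8-(triisopropylsilyl)oct-1-en-7-yn-3-yl]peroxy}pent-4-enoate (epimers at the ketal carbon) | CC(C)[Si](C(C)C)(C(C)C)C#CCCCC(OC)(C=C)OO[C@@H](C=C)CC(=O)OC
A6 | alternative 3 | methyl 2-[(3R)-6-methoxy-6-[5-(triisopropylsilyl)pent-4-yn-1-yl]-3,6-dihydro-1,2-dioxin-3-yl]acetate (C6 epimers) | CC(C)[Si](C(C)C)(C(C)C)C#CCCCC1(OC)C=C[C@@H](CC(=O)OC)OO1
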